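**Plan**

- Numbering used throughout: ring carbons C1 (methacrylate carbinol), C2, C3 (CHMe), C4 (C=O), C5 (CHOH), C6, C7/C8 (epoxide, methyl on C7), C9 (lactone CH–O), C10; then C11 (lactone α-carbon), C12 (lactone C=O), C13 (CH2OAc).
- Retrosynthesis first opens the lactone (C9–O acyl bond) and takes C9 back to a ketone. The carbonyl carbons C4 and C9 then face each other 1,6 across the ten-membered ring, with four atoms between them on either side, so joining them as a C4=C9 alkene folds the macrocycle into an octalin: ring A (C1–C4, C9, C10) fused to ring B (C4–C9, carrying the cis-epoxide).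
- The octalin is cut at C10=C11 (aldol condensation), at the epoxide oxygen, at C7=C8 (metathesis), C8–C9 (vinyl addition) and C4–C5 (aldol); ring A comes from crotonaldehyde and tert-butyl acetoacetate.
- Forward order: ring A, the C4 side chain, ring B, dienone by oxidative transposition, epoxide, deconjugation to the C4=C9 alkene, C10 alkylidene ester, C1 carbinol; ozonolysis then unveils the ten-membered ring, C9 reduction closes the butenolide, and acylation and desilylation finish.
- Stereochemistry: C3 from the organocatalyst; C5 from a trans-selective anti-aldol relayed through C4 (later sp2); C7/C8 by epoxidation anti to the C5 silyl ether; C1 by hydride attack anti to the C3 methyl; C9 by zinc chelation to the epoxide.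

Key step: step 14

Remark: the sense of induction in step 1 is assumed to follow the usual steric-shielding model for diarylprolinol silyl ethers, on which the (R)-catalyst leads to the (S)-enone 6; if the sense is opposite, the (S)-catalyst is used and nothing else changes.

**Route**

Step 1
Reactants: 1 tert-butyl acetoacetate; 2 (E)-crotonaldehyde
Product: 6 (S)-5-methylcyclohex-2-en-1-one, via Michael adduct 3 (not isolated), via cyclohexenone tert-butyl ester 4 (not isolated), via β-keto acid 5 (not isolated)
Conditions: (R)-2-{bis[3,5-bis(trifluoromethyl)phenyl](trimethylsilyloxy)methyl}pyrrolidine (10 mol %), PhCO2H (10 mol %), toluene, 23 °C; then TsOH·H2O (20 mol %), toluene, 80 °C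
Reagents that add atoms: none
Why: Iminium-catalysed Michael addition of the β-keto ester to the enal, then acid-mediated intramolecular aldol condensation, tert-butyl ester cleavage and decarboxylation (an organocatalytic Robinson-type annulation) should give the enone, with C3 set in the Michael step because the bulky diaryl(silyloxy)methyl group of the catalyst shields one face of the (E)-iminium ion.

Step 2
Reactants: 7 3-methylbut-3-en-1-ol
Product: 8 3-methylbut-3-enal
Conditions: Dess–Martin periodinane, NaHCO3, CH2Cl2, 0 °C; filtered solution used at once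
Reagents that add atoms: none
Why: Dess–Martin oxidation of the primary alcohol under buffered, non-basic conditions should give the β,γ-unsaturated aldehyde without migration of the double bond into conjugation, provided the solution is used immediately.

Step 3
Reactants: 6 (S)-5-methylcyclohex-2-en-1-one; 8 3-methylbut-3-enal
Product: 10 (5S,6S)-6-[(1S)-1-hydroxy-3-methylbut-3-en-1-yl]-5-methylcyclohex-2-en-1-one, via lithium enolate 9 (not isolated)
Conditions: LiN(iPr)2, THF, −78 °C; 8 (CH2Cl2 solution), −78 °C; AcOH, −78 °C
Reagents that add atoms: none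
Why: Kinetic α′-deprotonation and lithium aldol addition should create C4 trans to the adjacent C3 methyl (attack anti to the pseudoaxial methyl) and C5 through a Zimmerman–Traxler chair from the ring-locked (E)-enolate, which gives the anti C4/C5 aldol that corresponds to the 5S centre of the target.

Step 4
Reactants: 10 aldol adduct
Product: 11 (5S,6S)-6-[(1S)-1-(tert-butyldimethylsilyloxy)-3-methylbut-3-en-1-yl]-5-methylcyclohex-2-en-1-one
Conditions: TBSOTf, 2,6-lutidine, CH2Cl2, −78 °C
Reagents that add atoms: tert-butyldimethylsilyl trifluoromethanesulfonate, CC(C)(C)[Si](C)(C)OS(=O)(=O)C(F)(F)F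
Why: Silylation of a secondary β-hydroxy ketone with the silyl triflate and a hindered pyridine base is standard and blocks retro-aldol cleavage in the following steps.

Step 5
Reactants: 11 silyloxy enone
Product: 12 (5S,6S)-1-ethenyl-6-[(1S)-1-(tert-butyldimethylsilyloxy)-3-methylbut-3-en-1-yl]-5-methylcyclohex-2-en-1-ol (both C1 epimers)
Conditions: CH2=CHMgBr, CeCl3, THF, −78 °C; aq. NH4Cl
Reagents that add atoms: vinylmagnesium bromide, C=C[Mg]Br
Why: The organocerium reagent formed from the Grignard reagent should add 1,2 to the enone carbonyl without enolisation (Imamoto-type addition), and the new C9 carbinol centre may form as a mixture because it is removed in step 7.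

Step 6
Reactants: 12 vinyl carbinol
Product: 13 bicyclic dienol (4S,4aS,5S)-5-(tert-butyldimethylsilyloxy)-4,7-dimethyl-4,4a,5,6-tetrahydronaphthalen-8a(3H)-ol (both C8a epimers; route numbering: C1=C10 and C7=C8 alkenes with C9–OH)
Conditions: (H2IMes)(PCy3)Cl2Ru=CHPh (second-generation Grubbs catalyst, 5 mol %), CH2Cl2, 40 °C
Reagents that add atoms: none
Why: Ring-closing metathesis between the vinyl group and the 1,1-disubstituted alkene should close ring B as a trisubstituted cyclohexene with loss of ethene, while the endocyclic ring-A alkene stays a spectator.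

Step 7
Reactants: 13 bicyclic dienol
Product: 16 dienone (4S,4aR,5S)-5-(tert-butyldimethylsilyloxy)-4,7-dimethyl-4,4a,5,6-tetrahydronaphthalen-2(3H)-one, via tertiary chlorochromate ester 14 (not isolated), via transposed chlorochromate ester 15 (not isolated)
Conditions: pyridinium chlorochromate [C5H5NH][CrO3Cl], 4 Å molecular sieves, CH2Cl2, 23 °C
Reagents that add atoms: pyridinium chlorochromate, [O-][Cr](=O)(=O)Cl.c1cc[nH+]cc1
Why: In this Babler–Dauben oxidative transposition the tertiary chromate ester shifts [3,3] to C1 and is oxidised there to the enone, whereas the alternative shift to C7 gives a tertiary chromate that cannot be oxidised and reverts, so both C9 epimers should converge on one linearly conjugated dienone.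

Step 8
Reactants: 16 dienone
Product: 17 epoxy enone, the 7,8-epoxide of 16 with the oxygen trans to the C5 silyloxy group (route numbering 3S,4R,5S,7S,8R)
Conditions: mCPBA, NaHCO3, CH2Cl2, 0 °C
Reagents that add atoms: 3-chloroperoxybenzoic acid, O=C(OO)c1cccc(Cl)c1
Why: Prilezhaev epoxidation of a linear dienone occurs at the electron-rich γ,δ-alkene (C7=C8) and not at the enone alkene, and the peracid should approach the face of ring B opposite to the C5 silyloxy group, which sets 7S,8R (epoxide trans to the C5 oxygen, cis to the C3 methyl).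

Step 9
Reactants: 17 epoxy enone
Product: 19 epoxy octalinone with C1 ketone, C10 methylene and C4=C9 ring-fusion alkene (3S,5S,7S,8R), via potassium dienolate 18 (not isolated)
Conditions: KOtBu, tBuOH/THF, 0 °C; then 10 % aq. AcOH, 0 °C
Reagents that add atoms: none
Why: Deconjugation of an enone through its thermodynamic extended enolate and kinetic protonation at the α-carbon (C10) should move the double bond to the ring fusion, and C4 thereby gives up a stereocentre that served only as a relay.

Step 10
Reactants: 20 methyl bromopyruvate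
Product: 21 methyl 3-acetoxy-2-oxopropanoate
Conditions: KOAc, DMF, 0 → 23 °C
Reagents that add atoms: potassium acetate, [K+].CC(=O)[O-]
Why: SN2 displacement of the activated α-bromo ketone by acetate is fast under these mild conditions.

Step 11
Reactants: 19 epoxy octalinone; 21 methyl 3-acetoxy-2-oxopropanoate
Product: 25 alkylidene keto ester, methyl (2E)-3-acetoxy-2-(C10-ylidene)propanoate of the epoxy octalinone with the ester cis to C9 (3S,5S,7S,8R), via lithium dienolate 22 (not isolated), via lithium aldolate 23 (not isolated), via aldol acetate 24 (not isolated)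
Conditions: LiN(iPr)2, THF, −78 °C; 21, −78 °C; Ac2O, −78 → 0 °C; DBU, 0 → 23 °C
Reagents that add atoms: none
Why: Kinetic deprotonation at the doubly activated C10, aldol addition to the highly electrophilic keto carbonyl, in situ acetylation of the tertiary aldolate and E1cB elimination amount to an aldol condensation, and the alkene should form with the ester anti to the C1 carbonyl (dipole minimisation), that is, cis to C9 as the later lactonisation requires.

Step 12
Reactants: 25 alkylidene keto ester
Product: 26 allylic alcohol with C1–OH cis to the C3 methyl (1R,3S,5S,7S,8R)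
Conditions: NaBH4, CeCl3·7H2O, MeOH, −78 °C
Reagents that add atoms: none
Why: In this Luche 1,2-reduction of the cross-conjugated ketone, hydride should attack C1 from the face opposite to the pseudoaxial C3 methyl, giving the 1,3-cis carbinol (1R) as in the reduction of carvone to cis-carveol.

Step 13
Reactants: 26 allylic alcohol
Product: 27 key precursor, the C1 triethylsilyl ether of 26 (epoxy octalin with the C10 alkylidene ester)
Conditions: Et3SiCl, imidazole, DMF, 0 °C
Reagents that add atoms: chlorotriethylsilane, CC[Si](Cl)(CC)CC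
Why: Silylation under non-Lewis-acidic conditions spares the allylic epoxide, and the triethylsilyl ether keeps the C1 oxygen from engaging the C4 ketone or the zinc reagent after ring opening and can be removed later beside the TBS ether.

Step 14
Reactants: 27 epoxy octalin
Product: 30 ten-membered epoxy 1,6-diketone (C4 and C9 ketones; 1R,3S,5S,7S,8S), via primary ozonide 28 (not isolated), via ozonide 29 (not isolated)
Conditions: O3 (1.0 equiv, Sudan Red 7B as indicator), CH2Cl2, −78 °C; then Me2S, −78 → 23 °C
Reagents that add atoms: ozone, [O-][O+]=O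
Why: Ozone adds to the electron-rich tetrasubstituted C4=C9 alkene in a 1,3-dipolar cycloaddition, the primary ozonide 28 cycloreverts to a ketone and a carbonyl oxide that stay tethered and recombine to the ozonide 29, and dimethyl sulfide reduces this to the two ketones. The closest known reaction is the ozonolysis of bicyclo[4.4.0]dec-1(6)-enes to cyclodecane-1,6-diones, and the survival of the ester-conjugated alkene has its model in the γ,δ-selective ozonolysis of dienoates. The ten-membered ring is not closed by bond formation; it appears as the periphery of the bicycle when the bond shared by rings A and B is cleaved. No stereocentre is created, and C1, C3, C5, C7 and C8, all set on the rigid bicycle, are carried over unchanged. The step needs chemoselectivity for C4=C9 over C10=C11, which is secured by the ester and acetoxymethyl groups that make C10=C11 electron-poor, by one equivalent of ozone at −78 °C with an indicator dye, and by the absence of any other alkene, while the epoxide, esters and silyl ethers are inert. Neutral reductive work-up and immediate use of 30 should avoid transannular aldol reaction and epimerisation at C3.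

Step 15
Reactants: 30 epoxy diketone
Product: 33 hydroxy butenolide with C1–OH and C5–OTBS (1R,3S,5S,7S,8R,9R), via hydroxy ester 31 (not isolated), via triethylsilyl butenolide 32 (not isolated)
Conditions: Zn(BH4)2, Et2O, −78 → −20 °C; aq. NH4Cl; then PPTS, MeOH, 0 → 23 °C
Reagents that add atoms: none
Why: Zn(BH4)2 should reduce the C9 ketone 1,2 under chelation between the carbonyl and the epoxide oxygen (erythro-selective reduction of α,β-epoxy ketones), giving the 9R carbinol, which lactonises at once onto the cis ester to form the butenolide, after which PPTS in methanol cleaves the triethylsilyl ether selectively.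

Step 16
Reactants: 33 hydroxy butenolide
Product: 34 C1 methacrylate with C5–OTBS
Conditions: methacrylic anhydride, Et3N, DMAP (cat.), CH2Cl2, 0 → 23 °C
Reagents that add atoms: methacrylic anhydride, C=C(C)C(=O)OC(=O)C(C)=C
Why: DMAP-catalysed acylation of the only free hydroxyl group is standard, and the weakly basic conditions should leave the C3 and C5 centres beside the ketone untouched.

Step 17
Reactants: 34 silyl-protected target
Product: 35 CNP0359197.1
Conditions: HF·pyridine, pyridine, THF, 0 → 23 °C
Reagents that add atoms: none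
Why: Fluoride-mediated cleavage of the secondary TBS ether under pyridine-buffered conditions should free the C5 hydroxyl without opening the epoxide or the lactone and without touching the acetate or methacrylate.

**Compound list**

1 | tert-butyl acetoacetate | CC(=O)CC(=O)OC(C)(C)C | starting material
2 | (E)-crotonaldehyde | C/C=C/C=O | starting material
3 | Michael adduct, tert-butyl (3S)-2-acetyl-3-methyl-5-oxopentanoate (C2 epimers) | CC(=O)C(C(=O)OC(C)(C)C)[C@@H](C)CC=O | intermediate (not isolated)
4 | tert-butyl (6S)-6-methyl-2-oxocyclohex-3-ene-1-carboxylate (C1 epimers) | O=C1C=CC[C@H](C)C1C(=O)OC(C)(C)C | intermediate (not isolated)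
5 | (6S)-6-methyl-2-oxocyclohex-3-ene-1-carboxylic acid | O=C1C=CC[C@H](C)C1C(=O)O | intermediate (not isolated)
6 | (S)-5-methylcyclohex-2-en-1-one | O=C1C=CC[C@H](C)C1 | intermediate
7 | 3-methylbut-3-en-1-ol | C=C(C)CCO | starting material
8 | 3-methylbut-3-enal | C=C(C)CC=O | intermediate
9 | lithium cross-conjugated enolate of 6 (lithium 3-methylcyclohexa-1,5-dien-1-olate) | [Li]OC1=C[C@@H](C)CC=C1 | intermediate (not isolated)
10 | (5S,6S)-6-[(1S)-1-hydroxy-3-methylbut-3-en-1-yl]-5-methylcyclohex-2-en-1-one | O=C1C=CC[C@H](C)[C@H]1[C@@H](O)CC(C)=C | intermediate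
11 | (5S,6S)-6-[(1S)-1-(tert-butyldimethylsilyloxy)-3-methylbut-3-en-1-yl]-5-methylcyclohex-2-en-1-one | O=C1C=CC[C@H](C)[C@H]1[C@@H](O[Si](C)(C)C(C)(C)C)CC(C)=C | intermediate
12 | (5S,6S)-1-ethenyl-6-[(1S)-1-(tert-butyldimethylsilyloxy)-3-methylbut-3-en-1-yl]-5-methylcyclohex-2-en-1-ol, both C1 epimers | C=CC1(O)C=CC[C@H](C)[C@H]1[C@@H](O[Si](C)(C)C(C)(C)C)CC(C)=C | intermediate
13 | bicyclic dienol, (4S,4aS,5S)-5-(tert-butyldimethylsilyloxy)-4,7-dimethyl-4,4a,5,6-tetrahydronaphthalen-8a(3H)-ol, both C8a epimers | OC12C=CC[C@H](C)[C@H]1[C@@H](O[Si](C)(C)C(C)(C)C)CC(C)=C2 | intermediate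
14 | chlorochromate ester of 13 at the C9 oxygen | O=[Cr](=O)(Cl)OC12C=CC[C@H](C)[C@H]1[C@@H](O[Si](C)(C)C(C)(C)C)CC(C)=C2 | intermediate (not isolated)
15 | transposed chlorochromate ester, C1–OCrO2Cl with C9=C10 and C7=C8 alkenes | O=[Cr](=O)(Cl)OC1C[C@H](C)[C@H]2[C@@H](O[Si](C)(C)C(C)(C)C)CC(C)=CC2=C1 | intermediate (not isolated)
16 | dienone, (4S,4aR,5S)-5-(tert-butyldimethylsilyloxy)-4,7-dimethyl-4,4a,5,6-tetrahydronaphthalen-2(3H)-one | O=C1C[C@H](C)[C@H]2[C@@H](O[Si](C)(C)C(C)(C)C)CC(C)=CC2=C1 | intermediate
17 | epoxy enone, 7,8-epoxide of 16 trans to the C5 silyloxy group (3S,4R,5S,7S,8R) | O=C1C[C@H](C)[C@H]2[C@@H](O[Si](C)(C)C(C)(C)C)C[C@]3(C)O[C@@H]3C2=C1 | intermediate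
18 | potassium extended enolate of 17 (C1–OK, C1=C10 and C4=C9) | [K]OC1=CC2=C([C@@H](O[Si](C)(C)C(C)(C)C)C[C@]3(C)O[C@@H]32)[C@@H](C)C1 | intermediate (not isolated)
19 | epoxy octalinone, C1 ketone, C10 methylene, C4=C9 alkene (3S,5S,7S,8R) | O=C1CC2=C([C@@H](O[Si](C)(C)C(C)(C)C)C[C@]3(C)O[C@@H]32)[C@@H](C)C1 | intermediate
20 | methyl bromopyruvate (methyl 3-bromo-2-oxopropanoate) | COC(=O)C(=O)CBr | starting material
21 | methyl 3-acetoxy-2-oxopropanoate | COC(=O)C(=O)COC(C)=O | intermediate
22 | lithium extended enolate of 19 | [Li]OC1=CC2=C([C@@H](O[Si](C)(C)C(C)(C)C)C[C@]3(C)O[C@@H]32)[C@@H](C)C1 | intermediate (not isolated)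
23 | lithium aldolate, C10–C11(OLi)(CH2OAc)(CO2Me), C10 and C11 epimers | O=C1C(C(O[Li])(COC(C)=O)C(=O)OC)C2=C([C@@H](O[Si](C)(C)C(C)(C)C)C[C@]3(C)O[C@@H]32)[C@@H](C)C1 | intermediate (not isolated)
24 | tertiary acetate of the aldol, C10 and C11 epimers | O=C1C(C(OC(C)=O)(COC(C)=O)C(=O)OC)C2=C([C@@H](O[Si](C)(C)C(C)(C)C)C[C@]3(C)O[C@@H]32)[C@@H](C)C1 | intermediate (not isolated)
25 | alkylidene keto ester, C10=C11(CO2Me)(CH2OAc) with the ester cis to C9, C1 ketone (3S,5S,7S,8R) | O=C1/C(=C(\COC(C)=O)C(=O)OC)C2=C([C@@H](O[Si](C)(C)C(C)(C)C)C[C@]3(C)O[C@@H]32)[C@@H](C)C1 | intermediate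
26 | allylic alcohol, C1–OH cis to C3 methyl (1R,3S,5S,7S,8R) | O[C@H]1/C(=C(\COC(C)=O)C(=O)OC)C2=C([C@@H](O[Si](C)(C)C(C)(C)C)C[C@]3(C)O[C@@H]32)[C@@H](C)C1 | intermediate
27 | key precursor, C1 triethylsilyl ether of 26 (epoxy octalin) | CC[Si](CC)(CC)O[C@H]1/C(=C(\COC(C)=O)C(=O)OC)C2=C([C@@H](O[Si](C)(C)C(C)(C)C)C[C@]3(C)O[C@@H]32)[C@@H](C)C1 | intermediate
28 | primary ozonide (1,2,3-trioxolane across C4–C9; configuration at C4 and C9 not specified) | CC[Si](CC)(CC)O[C@H]1/C(=C(\COC(C)=O)C(=O)OC)C23OOOC2([C@@H](O[Si](C)(C)C(C)(C)C)C[C@]4(C)O[C@@H]43)[C@@H](C)C1 | intermediate (not isolated)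
29 | ozonide (1,2,4-trioxolane bridging C4 and C9; configuration at C4 and C9 not specified) | CC[Si](CC)(CC)O[C@H]1/C(=C(\COC(C)=O)C(=O)OC)C23OC(OO2)([C@@H](O[Si](C)(C)C(C)(C)C)C[C@]4(C)O[C@@H]43)[C@@H](C)C1 | intermediate (not isolated)
30 | ten-membered epoxy 1,6-diketone, C4 and C9 ketones, ester cis to C9 (1R,3S,5S,7S,8S) | CC[Si](CC)(CC)O[C@H]1/C(=C(\COC(C)=O)C(=O)OC)C(=O)[C@H]2O[C@@]2(C)C[C@H](O[Si](C)(C)C(C)(C)C)C(=O)[C@@H](C)C1 | intermediate
31 | hydroxy ester, 9R carbinol (1R,3S,5S,7S,8R,9R) | CC[Si](CC)(CC)O[C@H]1/C(=C(\COC(C)=O)C(=O)OC)[C@@H](O)[C@H]2O[C@@]2(C)C[C@H](O[Si](C)(C)C(C)(C)C)C(=O)[C@@H](C)C1 | intermediate (not isolated)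
32 | butenolide with C1–OSiEt3 and C5–OTBS | CC[Si](CC)(CC)O[C@@H]1C[C@H](C)C(=O)[C@@H](O[Si](C)(C)C(C)(C)C)C[C@]2(C)O[C@@H]2[C@@H]2OC(=O)C(COC(C)=O)=C21 | intermediate (not isolated)
33 | hydroxy butenolide with C1–OH and C5–OTBS | O[C@@H]1C[C@H](C)C(=O)[C@@H](O[Si](C)(C)C(C)(C)C)C[C@]2(C)O[C@@H]2[C@@H]2OC(=O)C(COC(C)=O)=C21 | intermediate
34 | C1 methacrylate with C5–OTBS | C=C(C)C(=O)O[C@@H]1C[C@H](C)C(=O)[C@@H](O[Si](C)(C)C(C)(C)C)C[C@]2(C)O[C@@H]2[C@@H]2OC(=O)C(COC(C)=O)=C21 | intermediate
35 | CNP0359197.1 (1R,3S,5S,7S,8R,9R in the route numbering) | C=C(C)C(=O)O[C@@H]1C[C@H](C)C(=O)[C@@H](O)C[C@]2(C)O[C@@H]2[C@@H]2OC(=O)C(COC(C)=O)=C21 | target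

**Step count**

Total: 17 steps. Longest linear sequence: 15 steps (steps 1, 3–9 and 11–17); steps 2 and 10 prepare the two side-chain reagents.

**Steps most likely to fail**

1. Step 9. The extended enolate may expel the C5 silyloxy group (vinylogous β-elimination, followed by aromatisation of ring B), or the β,γ-enone may slip back into conjugation during work-up. The fallback sets out from 17 and avoids a metal enolate: condensation with pyrrolidine (MeOH, 23 °C) should give the through-conjugated dienamine F1, and buffered hydrolysis (NaOAc/AcOH, aq. THF, 0 °C), which protonates the dienamine kinetically at C10, should release the β,γ-enone; the route is rejoined at 19.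

2. Step 11. Proton transfer from the enolisable keto ester to the dienolate, or retro-aldol cleavage before the aldolate is acetylated, may leave 19 unchanged. The fallback sets out from 19 and replaces the reversible aldol by an irreversible epoxide trap. Dienolate 22 is treated with methyl bromopyruvate 20 (THF, −78 → 0 °C); the lithium bromo-aldolate F2 should close at once to the glycidic ester F3 (Darzens-type closure). DBU then opens the oxirane by E1cB elimination from C10 to give the hydroxymethyl alkylidene ketone F4, and acetylation (Ac2O, pyridine) rejoins the route at 25.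

3. Step 15. Hydride delivery in the flexible ten-membered ring may show poor facial selectivity if the zinc chelate with the epoxide does not dominate, and conjugate reduction of the ene-dicarbonyl unit may compete. The fallback sets out from 30 and replaces substrate control by reagent control: 1,2-reduction with (R)-2-methyl-CBS-oxazaborolidine and catecholborane (toluene, −78 °C), in which the alkenyl side of the ketone is taken as the large group, should give 31, and the same lactonisation and PPTS/MeOH treatment rejoin the route at 33. This fallback makes no compound beyond those already listed (entry F0: none).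

**Further compounds**

F1 | step 9 | through-conjugated dienamine of 17, 1-pyrrolidinyl diene with C1=C10 and C4=C9 | C1(N4CCCC4)=CC2=C([C@@H](O[Si](C)(C)C(C)(C)C)C[C@]3(C)O[C@@H]32)[C@@H](C)C1
F2 | step 11 | lithium bromo-aldolate, C10–C11(OLi)(CH2Br)(CO2Me), C10 and C11 epimers | O=C1C(C(O[Li])(CBr)C(=O)OC)C2=C([C@@H](O[Si](C)(C)C(C)(C)C)C[C@]3(C)O[C@@H]32)[C@@H](C)C1
F3 | step 11 | glycidic ester, methyl 2-(C10-yl)oxirane-2-carboxylate of the epoxy octalinone, C10 and C11 epimers | O=C1C(C4(CO4)C(=O)OC)C2=C([C@@H](O[Si](C)(C)C(C)(C)C)C[C@]3(C)O[C@@H]32)[C@@H](C)C1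
F4 | step 11 | hydroxymethyl alkylidene ketone, C10=C11(CO2Me)(CH2OH) with the ester cis to C9 | O=C1/C(=C(\CO)C(=O)OC)C2=C([C@@H](O[Si](C)(C)C(C)(C)C)C[C@]3(C)O[C@@H]32)[C@@H](C)C1
F0 | step 15 | none | none
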